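The synthesis hinges on disconnecting both C–O bonds at carbon C6 of the 1,2-dioxane ring (C6–O1 and C6–OMe). The key step exploits the fact that C6, bonded to ring oxygen O1 and to OMe, is a peroxyketal carbon whose C–O bonds form reversibly: in acidic methanol the C3 hydroperoxide of an open-chain precursor adds to its C6 ketone, closes the ring and installs the methoxy group in one operation, while C6 equilibrates, directed by C3, to the chair with axial methoxy and equatorial carbon substituents. The precursor is methyl (3S,12E)-3-hydroperoxy-6-oxodocos-12-en-10-ynoate, which already holds the whole enyne chain; its C3 centre comes from amine-catalysed enantioselective peroxidation of an enal.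

Key step: step 11

Remark: counting the carbons of the target SMILES gives a sixteen-carbon side chain at C6, (E)-hexadec-6-en-4-yn-1-yl, and the names below use this count; ring atoms are numbered O1, O2, C3 (acetic acid arm), C4, C5, C6 (ketal carbon).

Remark: the (R) configuration of the catalyst in step 8 is assigned from the usual facial shielding model for iminium ions of diarylprolinol silyl ethers (attack on the Si face of C3 of the E enal gives 3S).

Step 1
Reactants: 1 hex-5-ynoic acid
Product: 3 N-methoxy-N-methylhex-5-ynamide, via 1-(hex-5-ynoyl)imidazole 2 (not isolated)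
Conditions: CDI (1.1 equiv), CH2Cl2, rt, 1 h; then MeNH(OMe)·HCl (1.2 equiv), rt, 12 h
Reagents that add atoms: N,O-dimethylhydroxylamine hydrochloride, CNOC.Cl; 1,1'-carbonyldiimidazole, O=C(n1ccnc1)n1ccnc1 (its imidazolyl group stays only in 2)
Why: Amide coupling through an acyl imidazole: the acid is activated with loss of CO2 and the imidazolide is displaced by the hydroxylamine to give the Weinreb amide, the terminal alkyne being inert.

Step 2
Reactants: 4 undec-1-yne
Product: 6 (E)-1-iodoundec-1-ene, via (E)-undec-1-enylzirconocene chloride 5 (not isolated)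
Conditions: Cp2Zr(H)Cl (1.3 equiv), THF, rt, dark; then I2 (1.2 equiv), 0 °C
Reagents that add atoms: iodine, II; zirconocene chloride hydride Cp2Zr(H)Cl, [H][Zr](Cl)(C1C=CC=C1)C1C=CC=C1 (its zirconium stays only in 5)
Why: Hydrozirconation of a terminal alkyne places zirconium on the terminal carbon by syn addition and iodinolysis of the C–Zr bond occurs with retention, so only the E alkenyl iodide should form.

Step 3
Reactants: 3 N-methoxy-N-methylhex-5-ynamide; 6 (E)-1-iodoundec-1-ene
Product: 7 (E)-N-methoxy-N-methylheptadec-7-en-5-ynamide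
Conditions: Pd(PPh3)4 (3 mol%), CuI (6 mol%), Et3N (3 equiv), THF, rt, degassed
Reagents that add atoms: none
Why: Sonogashira coupling of a terminal alkyne with an alkenyl iodide proceeds at room temperature with retention of the alkene geometry and is compatible with the Weinreb amide.

Step 4
Reactants: 7 (E)-N-methoxy-N-methylheptadec-7-en-5-ynamide; 8 2-(2-bromoethyl)-1,3-dioxolane
Product: 11 (E)-1-(1,3-dioxolan-2-yl)nonadec-9-en-7-yn-3-one, via [2-(1,3-dioxolan-2-yl)ethyl]magnesium bromide 9 (not isolated), via bromomagnesium hemiaminal chelate 10 (not isolated)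
Conditions: 8 (2 equiv), Mg turnings, THF, 25–30 °C; then 7, THF, 0 °C; H2O, then aq. NH4Cl
Reagents that add atoms: magnesium, [Mg] (stays only in 9 and 10)
Why: Weinreb ketone synthesis: the Grignard reagent adds only once because the chelated tetrahedral adduct persists until aqueous work-up, while the enyne and the acetal are indifferent to the reagent.

Step 5
Reactants: 11 (E)-1-(1,3-dioxolan-2-yl)nonadec-9-en-7-yn-3-one
Product: 12 (E)-4-oxoicos-10-en-8-ynal
Conditions: 1 M aq. HCl/THF (1:3), rt; extractive work-up, used crude at once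
Reagents that add atoms: water, O
Why: Acid-catalysed acetal hydrolysis frees the aldehyde under conditions that leave ketone and enyne untouched, and immediate use of the 1,4-keto aldehyde forestalls aldol or furan formation.

Step 6
Reactants: 12 (E)-4-oxoicos-10-en-8-ynal; 13 (triphenylphosphoranylidene)acetaldehyde
Product: 14 (2E,12E)-6-oxodocosa-2,12-dien-10-ynal
Conditions: 13 (1.1 equiv), toluene, 50 °C
Reagents that add atoms: none
Why: Wittig reaction of a stabilised ylide is selective for the aldehyde over the ketone and should give the E enal, the limited amount of ylide curbing a second homologation.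

Step 7
Reactants: 15 2,3-dimethylbut-2-ene
Product: 17 2-methoxypropan-2-yl hydroperoxide, via acetone O-oxide 16 (not isolated)
Conditions: O3, MeOH/CH2Cl2 (1:4), −78 °C; N2 purge; concentrated cold behind a shield and kept as a stock solution
Reagents that add atoms: ozone, [O-][O+]=O; methanol, CO
Why: Criegee ozonolysis in a participating solvent: ozone cleaves the symmetrical alkene into acetone and a carbonyl oxide that methanol captures as the α-methoxy hydroperoxide.

Step 8
Reactants: 14 (2E,12E)-6-oxodocosa-2,12-dien-10-ynal; 17 2-methoxypropan-2-yl hydroperoxide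
Product: 19 (3S,12E)-3-[(2-methoxypropan-2-yl)peroxy]-6-oxodocos-12-en-10-ynoic acid, via (3S)-peroxy aldehyde 18 (not isolated)
Conditions: 17 (2.5 equiv), (R)-2-{bis[3,5-bis(trifluoromethyl)phenyl](trimethylsilyloxy)methyl}pyrrolidine (10 mol%), PhCO2H (10 mol%), toluene, −10 °C; then t-BuOH/H2O, 2-methylbut-2-ene (excess), NaH2PO4, NaClO2, 0 °C
Reagents that add atoms: sodium chlorite, [Na+].[O-]Cl=O
Why: Amine-catalysed enantioselective conjugate peroxidation under iminium-ion activation, in which the (R)-diarylprolinol silyl ether blocks the Re face of C3 so that the hydroperoxide oxygen adds to the Si face and sets 3S, is followed in the same flask by Pinnick oxidation, which spares ketone, enyne and peroxyketal and removes the aldehyde before retro-addition can erode C3.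

Step 9
Reactants: 19 (3S,12E)-3-[(2-methoxypropan-2-yl)peroxy]-6-oxodocos-12-en-10-ynoic acid
Product: 20 methyl (3S,12E)-3-[(2-methoxypropan-2-yl)peroxy]-6-oxodocos-12-en-10-ynoate
Conditions: TMSCHN2 (1.5 equiv), toluene/MeOH (4:1), 0 °C
Reagents that add atoms: (trimethylsilyl)diazomethane, C[Si](C)(C)C=[N+]=[N-]
Why: Diazoalkane esterification of the carboxylic acid is neutral and fast, so the base-sensitive β-peroxy carbonyl unit and the acid-sensitive peroxyketal should both survive.

Step 10
Reactants: 20 methyl (3S,12E)-3-[(2-methoxypropan-2-yl)peroxy]-6-oxodocos-12-en-10-ynoate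
Product: 21 methyl (3S,12E)-3-hydroperoxy-6-oxodocos-12-en-10-ynoate
Conditions: AcOH/THF/H2O (4:2:1), rt; toluene azeotrope; used crude
Reagents that add atoms: none
Why: Mild acid hydrolysis of the mixed peroxyketal releases the hydroperoxide without touching ester or enyne, and the expected ring–chain equilibrium of the product with its peroxyhemiketal 22 is harmless because both forms feed step 11.

Step 11
Reactants: 21 methyl (3S,12E)-3-hydroperoxy-6-oxodocos-12-en-10-ynoate
Product: 24 methyl 2-[(3S,6R)-6-[(E)-hexadec-6-en-4-yn-1-yl]-6-methoxy-1,2-dioxan-3-yl]acetate, via peroxyhemiketal 22 (not isolated), via cyclic peroxycarbenium ion 23 (not isolated)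
Conditions: TsOH·H2O (10 mol%), dry MeOH (0.05 M), 3 Å MS, rt, until the C6 epimer ratio no longer changes; solid NaHCO3 quench
Reagents that add atoms: methanol, CO
Why: The terminal hydroperoxide oxygen O1 adds to the protonated C6 ketone to give hemiketal 22, acid ionises its hydroxyl to the peroxycarbenium ion 23, and methanol adds to C6, so that C6–O1 and C6–OMe are both made by reversible events. The closest known reaction type is the acid-catalysed conversion of β- and γ-hydroperoxy ketones, or their cyclic peroxyhemiketals, into 3-alkoxy-1,2-dioxolanes and 3-alkoxy-1,2-dioxanes in alcohols. The 1,2-dioxane closes in a 6-exo-trig mode, O1 attacking the carbonyl carbon whose C=O bond lies outside the new ring. The new stereocentre C6 is set under thermodynamic control by the fixed C3 centre: with the C3 ester arm equatorial, the chair with axial methoxy (anomeric stabilisation by O1) and equatorial enyne chain should be lowest in energy, which is the 3,6-cis (3S,6R) isomer, and axial capture of 23 points to the same isomer. The step needs diastereoselectivity at C6 and chemoselectivity against open-chain dimethyl ketal formation, O–O cleavage and ester exchange; equilibration, the intramolecular six-membered closure and the use of a methyl ester in methanol secure these, and the enyne is inert to dilute sulfonic acid.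

Step 12
Reactants: 24 methyl 2-[(3S,6R)-6-[(E)-hexadec-6-en-4-yn-1-yl]-6-methoxy-1,2-dioxan-3-yl]acetate
Product: 25 2-[(3S,6R)-6-[(E)-hexadec-6-en-4-yn-1-yl]-6-methoxy-1,2-dioxan-3-yl]acetic acid
Conditions: LiOH·H2O (3 equiv), THF/H2O (3:1), 0 °C; then cold 0.5 M HCl to pH 4, extraction
Reagents that add atoms: lithium hydroxide, [Li+].[OH-] (its oxygen ends in the carboxyl group)
Why: Saponification at 0 °C should cleave the unhindered methyl ester faster than hydroxide deprotonates C2, so the base-stable peroxyketal and the C3 centre are kept, and brief acidification to pH 4 is too mild to reopen the ketal.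

Compound list

1 | hex-5-ynoic acid | C#CCCCC(=O)O | starting material
2 | 1-(hex-5-ynoyl)imidazole | C#CCCCC(=O)n1ccnc1 | intermediate
3 | N-methoxy-N-methylhex-5-ynamide | C#CCCCC(=O)N(C)OC | intermediate
4 | undec-1-yne | C#CCCCCCCCCC | starting material
5 | (E)-undec-1-enylzirconocene chloride, chlorobis(cyclopentadienyl)[(E)-undec-1-en-1-yl]zirconium | CCCCCCCCC/C=C/[Zr](Cl)(C1C=CC=C1)C1C=CC=C1 | intermediate
6 | (E)-1-iodoundec-1-ene | CCCCCCCCC/C=C/I | intermediate
7 | (E)-N-methoxy-N-methylheptadec-7-en-5-ynamide | CCCCCCCCC/C=C/C#CCCCC(=O)N(C)OC | intermediate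
8 | 2-(2-bromoethyl)-1,3-dioxolane | BrCCC1OCCO1 | starting material
9 | [2-(1,3-dioxolan-2-yl)ethyl]magnesium bromide | Br[Mg]CCC1OCCO1 | intermediate
10 | bromomagnesium hemiaminal chelate, bromomagnesium (E)-1-(1,3-dioxolan-2-yl)-3-[methoxy(methyl)amino]nonadec-9-en-7-yn-3-olate | CCCCCCCCC/C=C/C#CCCCC(O[Mg]Br)(CCC1OCCO1)N(C)OC | intermediate
11 | (E)-1-(1,3-dioxolan-2-yl)nonadec-9-en-7-yn-3-one | CCCCCCCCC/C=C/C#CCCCC(=O)CCC1OCCO1 | intermediate
12 | (E)-4-oxoicos-10-en-8-ynal | CCCCCCCCC/C=C/C#CCCCC(=O)CCC=O | intermediate
13 | (triphenylphosphoranylidene)acetaldehyde | O=CC=P(c1ccccc1)(c1ccccc1)c1ccccc1 | starting material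
14 | (2E,12E)-6-oxodocosa-2,12-dien-10-ynal | CCCCCCCCC/C=C/C#CCCCC(=O)CC/C=C/C=O | intermediate
15 | 2,3-dimethylbut-2-ene | CC(C)=C(C)C | starting material
16 | acetone O-oxide (propan-2-one O-oxide, carbonyl oxide) | CC(C)=[O+][O-] | intermediate
17 | 2-methoxypropan-2-yl hydroperoxide | COC(C)(C)OO | intermediate
18 | (3S,12E)-3-[(2-methoxypropan-2-yl)peroxy]-6-oxodocos-12-en-10-ynal | CCCCCCCCC/C=C/C#CCCCC(=O)CC[C@@H](CC=O)OOC(C)(C)OC | intermediate
19 | (3S,12E)-3-[(2-methoxypropan-2-yl)peroxy]-6-oxodocos-12-en-10-ynoic acid | CCCCCCCCC/C=C/C#CCCCC(=O)CC[C@@H](CC(=O)O)OOC(C)(C)OC | intermediate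
20 | methyl (3S,12E)-3-[(2-methoxypropan-2-yl)peroxy]-6-oxodocos-12-en-10-ynoate | CCCCCCCCC/C=C/C#CCCCC(=O)CC[C@@H](CC(=O)OC)OOC(C)(C)OC | intermediate
21 | methyl (3S,12E)-3-hydroperoxy-6-oxodocos-12-en-10-ynoate | CCCCCCCCC/C=C/C#CCCCC(=O)CC[C@@H](CC(=O)OC)OO | intermediate
22 | methyl 2-[(3S)-6-[(E)-hexadec-6-en-4-yn-1-yl]-6-hydroxy-1,2-dioxan-3-yl]acetate (peroxyhemiketal, both C6 epimers) | CCCCCCCCC/C=C/C#CCCCC1(O)CC[C@@H](CC(=O)OC)OO1 | intermediate
23 | cyclic peroxycarbenium ion, (3S)-6-[(E)-hexadec-6-en-4-yn-1-yl]-3-(2-methoxy-2-oxoethyl)-4,5-dihydro-3H-1,2-dioxin-1-ium (C6=O1 cation from 22 by loss of hydroxide) | CCCCCCCCC/C=C/C#CCCCC1=[O+]O[C@H](CC(=O)OC)CC1 | intermediate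
24 | methyl 2-[(3S,6R)-6-[(E)-hexadec-6-en-4-yn-1-yl]-6-methoxy-1,2-dioxan-3-yl]acetate | CCCCCCCCC/C=C/C#CCCC[C@]1(OC)CC[C@@H](CC(=O)OC)OO1 | intermediate
25 | 2-[(3S,6R)-6-[(E)-hexadec-6-en-4-yn-1-yl]-6-methoxy-1,2-dioxan-3-yl]acetic acid | CCCCCCCCC/C=C/C#CCCC[C@]1(OC)CC[C@@H](CC(=O)O)OO1 | target

Total step count: 12. Longest linear sequence: 10 steps (1, 3, 4, 5, 6, 8, 9, 10, 11, 12); steps 2 and 7 are side branches.

Steps most likely to fail

Step 8. The catalyst-bound enamine that forms after peroxide addition may be diverted before it is protonated, either by closing onto the O–O bond (epoxide formation with loss of the peroxide) or by closing onto the C6 ketone (five-membered aldol). The adduct may also revert by retro-addition, and facial control at C3 may be incomplete. The sense of induction rests on the shielding model and would be checked on the first sample; the (S) catalyst is equally accessible. The fallback removes the ketone from the aminocatalytic step by carrying C6 at the alcohol oxidation level. Setting out from 11, reduction with NaBH4 (MeOH, 0 °C) should give (E)-1-(1,3-dioxolan-2-yl)nonadec-9-en-7-yn-3-ol F1 (racemic at the carbinol carbon, which is of no consequence). Silylation with TBSCl and imidazole (DMF) should give tert-butyl{[(E)-1-(1,3-dioxolan-2-yl)nonadec-9-en-7-yn-3-yl]oxy}dimethylsilane F2, and acetal hydrolysis with PPTS in wet acetone (50 °C) should give (E)-4-[(tert-butyldimethylsilyl)oxy]icos-10-en-8-ynal F3. Homologation with ylide 13 should give (2E,12E)-6-[(tert-butyldimethylsilyl)oxy]docosa-2,12-dien-10-ynal F4. The conditions of step 8 should then give (3S,12E)-6-[(tert-butyldimethylsilyl)oxy]-3-[(2-methoxypropan-2-yl)peroxy]docos-12-en-10-ynoic acid F5, and those of step 9 methyl (3S,12E)-6-[(tert-butyldimethylsilyl)oxy]-3-[(2-methoxypropan-2-yl)peroxy]docos-12-en-10-ynoate F6. TBAF buffered with AcOH (THF) should free methyl (3S,12E)-6-hydroxy-3-[(2-methoxypropan-2-yl)peroxy]docos-12-en-10-ynoate F7, and Dess–Martin periodinane (NaHCO3, CH2Cl2), which tolerates peroxyketals, should restore the ketone and rejoin the route at 20.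

Step 11. Equilibration at C6 may stop short and leave the 3,6-trans epimer, the ketone may be drained into its open-chain dimethyl ketal, or prolonged exposure to protic acid may heterolyse the O–O bond (Hock or Criegee-type fragmentation). The fallback replaces protic equilibration by an aprotic, kinetically controlled silyl-transfer ketalisation. Setting out from 21 (with its ring tautomer 22), MeOTMS (5 equiv) and TMSOTf (5 mol%) in CH2Cl2 at −78 °C, quenched with pyridine, should generate ion 23 at low temperature. Axial capture on the half-chair with the C3 arm pseudo-equatorial should deliver the same (3S,6R) isomer, and the sequence comes back to the route at 24 without any new compound (F0).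

Step 12. Hydroxide may remove a C2 proton and expel the peroxide oxygen O2 (ring opening by β-elimination, with loss or scrambling of C3), or attack the C3–H in a Kornblum–DeLaMare-type fragmentation; the acidification may also hydrolyse the ketal. The fallback is a neutral biocatalytic hydrolysis. Setting out from 24, pig liver esterase in pH 7 phosphate buffer with 10% acetone as co-solvent at rt, followed by extraction at pH 5, should give 25 directly without free hydroxide or strong acid and without any new compound (F0).

Further compounds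

F1 | step 8 | (E)-1-(1,3-dioxolan-2-yl)nonadec-9-en-7-yn-3-ol | CCCCCCCCC/C=C/C#CCCCC(O)CCC1OCCO1
F2 | step 8 | tert-butyl{[(E)-1-(1,3-dioxolan-2-yl)nonadec-9-en-7-yn-3-yl]oxy}dimethylsilane | CCCCCCCCC/C=C/C#CCCCC(O[Si](C)(C)C(C)(C)C)CCC1OCCO1
F3 | step 8 | (E)-4-[(tert-butyldimethylsilyl)oxy]icos-10-en-8-ynal | CCCCCCCCC/C=C/C#CCCCC(O[Si](C)(C)C(C)(C)C)CCC=O
F4 | step 8 | (2E,12E)-6-[(tert-butyldimethylsilyl)oxy]docosa-2,12-dien-10-ynal | CCCCCCCCC/C=C/C#CCCCC(O[Si](C)(C)C(C)(C)C)CC/C=C/C=O
F5 | step 8 | (3S,12E)-6-[(tert-butyldimethylsilyl)oxy]-3-[(2-methoxypropan-2-yl)peroxy]docos-12-en-10-ynoic acid | CCCCCCCCC/C=C/C#CCCCC(O[Si](C)(C)C(C)(C)C)CC[C@@H](CC(=O)O)OOC(C)(C)OC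
F6 | step 8 | methyl (3S,12E)-6-[(tert-butyldimethylsilyl)oxy]-3-[(2-methoxypropan-2-yl)peroxy]docos-12-en-10-ynoate | CCCCCCCCC/C=C/C#CCCCC(O[Si](C)(C)C(C)(C)C)CC[C@@H](CC(=O)OC)OOC(C)(C)OC
F7 | step 8 | methyl (3S,12E)-6-hydroxy-3-[(2-methoxypropan-2-yl)peroxy]docos-12-en-10-ynoate | CCCCCCCCC/C=C/C#CCCCC(O)CC[C@@H](CC(=O)OC)OOC(C)(C)OC
F0 | step 11 | none | none
F0 | step 12 | none | none
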